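The synthesis rests on the cyclohexene ring of the cis‑octalin (C1, C2, C3=C4, C4a, C8a): its C3=C4 double bond is read as the former central bond of a diene and is cut together with the ring‑fusion bond C4a–C8a. In one pot, a Suzuki–Miyaura coupling joins an (E)‑propenylboronate to a linear (E)‑iodoalkene bearing a (Z)‑enoate, and the resulting triene closes both carbocycles by intramolecular Diels–Alder reaction, setting four contiguous stereocentres. The resolved octalin aldehyde is then added to a lithiated 2,4‑bis(allyloxy)pyridine that already carries the oxygenated cyclohexene; enone epoxidation, reduction, deallylation and N‑hydroxylation complete the target.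

Key step: step 4

Remark: C1–C8a are octalin locants, C1′–C6′ those of the oxygenated cyclohexane (C1′ on the pyridine, C6′ the neighbouring oxirane carbon), "Oct" is the (1R,2S,4aR,8aR)-2-methyl-1,2,4a,5,6,7,8,8a-octahydronaphthalen-1-yl group, and enone 14 is assumed to be a commercial building block.

Step 1
Reactants: 1 hept-6-yn-1-ol
Product: 2 (E)-7-iodohept-6-en-1-ol
Conditions: Cp2Zr(H)Cl (2.2 equiv), CH2Cl2, rt; then I2, 0 °C
Reagents that add atoms: iodine, [I][I]
Why: Hydrozirconation–iodination: after one equivalent of Cp2Zr(H)Cl is consumed by the hydroxyl group, syn anti‑Markovnikov addition of Zr–H to the terminal alkyne and iodinolysis of the alkenyl–zirconium bond with retention should give only the (E)‑iodoalkene.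

Step 2
Reactants: 2 (E)-7-iodohept-6-en-1-ol
Product: 3 (E)-7-iodohept-6-enal
Conditions: Dess–Martin periodinane, CH2Cl2, rt
Reagents that add atoms: none
Why: Dess–Martin oxidation should convert the primary alcohol into the aldehyde without touching the alkenyl iodide.

Step 3
Reactants: 3 (E)-7-iodohept-6-enal
Product: 4 methyl (2Z,8E)-9-iodonona-2,8-dienoate
Conditions: (CF3CH2O)2P(O)CH2CO2Me, KN(SiMe3)2, 18-crown-6, THF, −78 °C
Reagents that add atoms: methyl bis(2,2,2-trifluoroethyl)phosphonoacetate, COC(=O)CP(=O)(OCC(F)(F)F)OCC(F)(F)F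
Why: Still–Gennari olefination: the adduct of the electron‑poor trifluoroethyl phosphonate anion collapses before it can equilibrate, so the kinetic (Z)‑enoate should be formed.

Step 4
Reactants: 4 methyl (2Z,8E)-9-iodonona-2,8-dienoate; 5 (E)-4,4,5,5-tetramethyl-2-(prop-1-en-1-yl)-1,3,2-dioxaborolane
Product: 7 methyl rac-(1S,2S,4aR,8aR)-2-methyl-1,2,4a,5,6,7,8,8a-octahydronaphthalene-1-carboxylate, via methyl (2Z,8E,10E)-dodeca-2,8,10-trienoate 6 (not isolated)
Conditions: Pd(dppf)Cl2 (5 mol %), CsF, 1,4-dioxane, 65 °C; then BHT, 150 °C, sealed tube, same pot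
Reagents that add atoms: none
Why: Oxidative addition of the alkenyl iodide of 4 to palladium, fluoride‑assisted transmetalation of boronate 5 and reductive elimination (Suzuki–Miyaura coupling) join C3 to C4 with retention of both alkene geometries and give triene 6, whose (E,E)‑diene then adds to the tethered (Z)‑enoate in a concerted suprafacial intramolecular Diels–Alder reaction on heating. The closest known reaction type is the domino cross‑coupling/intramolecular Diels–Alder sequence, in which a diene assembled by palladium‑catalysed alkenyl–alkenyl coupling cyclises in the same flask. The cyclohexene ring (C1, C2, C3, C4, C4a, C8a) is closed by the [4+2] cycloaddition, which forms C1–C2 and C4a–C8a and turns the new C3–C4 bond into the ring alkene, and the cyclohexane ring (C4a, C5–C8, C8a) is closed by the same C4a–C8a bond through the four‑carbon tether. At C2 and C4a the (E,E)‑diene puts the methyl group and the C5 methylene on one face, at C1 and C8a the (Z)‑dienophile puts the ester and the C8 methylene on one face, and the endo transition state (ester and tether both under the diene) relates the two pairs so that the ring fusion is cis and all four substituents lie on the same face. The step needs endo over exo selectivity, which the (Z)‑enoate should favour because only the endo mode keeps the activating ester under the diene whereas the exo mode leads to the trans‑fused isomer; no chiral element is present, so 7 is racemic. C1 is then the only centre that differs from the target and is corrected in step 5, and the enantiomers are separated in steps 7 and 8.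

Step 5
Reactants: 7 methyl rac-(1S,2S,4aR,8aR)-2-methyl-1,2,4a,5,6,7,8,8a-octahydronaphthalene-1-carboxylate
Product: 8 methyl rac-(1R,2S,4aR,8aR)-2-methyl-1,2,4a,5,6,7,8,8a-octahydronaphthalene-1-carboxylate
Conditions: NaOMe, MeOH, 60 °C
Reagents that add atoms: none
Why: Base‑mediated epimerisation through the ester enolate should move the C1 ester from the crowded all‑cis arrangement to the equatorial position trans to both the C2 methyl group and the C8a–C8 bond, the thermodynamic configuration, while the three non‑enolisable centres stay fixed.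

Step 6
Reactants: 8 methyl rac-(1R,2S,4aR,8aR)-2-methyl-1,2,4a,5,6,7,8,8a-octahydronaphthalene-1-carboxylate
Product: 9 rac-(1R,2S,4aR,8aR)-2-methyl-1,2,4a,5,6,7,8,8a-octahydronaphthalene-1-carbaldehyde
Conditions: i-Bu2AlH, CH2Cl2, −78 °C
Reagents that add atoms: none
Why: Partial reduction: at low temperature i-Bu2AlH should add once to the hindered ester, and the aluminium hemiacetal collapses to the aldehyde only on work‑up.

Step 7
Reactants: 9 rac-(1R,2S,4aR,8aR)-2-methyl-1,2,4a,5,6,7,8,8a-octahydronaphthalene-1-carbaldehyde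
Product: 10 (4R,5R)-1,3-dimethyl-2-(Oct)-4,5-diphenylimidazolidine
Conditions: (1R,2R)-N,N′-dimethyl-1,2-diphenylethane-1,2-diamine, 4 Å molecular sieves, Et2O, rt; chromatographic separation of the two aminals
Reagents that add atoms: (1R,2R)-N,N′-dimethyl-1,2-diphenylethane-1,2-diamine, CN[C@H](c1ccccc1)[C@H](NC)c1ccccc1
Why: Resolution through diastereomeric aminals: the C2‑symmetric diamine condenses with each aldehyde enantiomer to one imidazolidine without creating a new stereocentre, so the racemate becomes two separable diastereomers, and the absolute configuration of the octalin is fixed by taking the aminal of the (1R,2S,4aR,8aR) aldehyde.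

Step 8
Reactants: 10 (4R,5R)-1,3-dimethyl-2-(Oct)-4,5-diphenylimidazolidine
Product: 11 (1R,2S,4aR,8aR)-2-methyl-1,2,4a,5,6,7,8,8a-octahydronaphthalene-1-carbaldehyde
Conditions: 2% aq. HCl, Et2O, 0 °C
Reagents that add atoms: water, O
Why: Mild acid hydrolysis of the aminal should return the aldehyde and the diamine without touching the alkene, and the α‑centre is already in its thermodynamic configuration.

Step 9
Reactants: 12 5-bromo-2,4-dichloropyridine
Product: 13 2,4-bis(allyloxy)-5-bromopyridine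
Conditions: prop-2-en-1-ol, NaH, DMF, 0 → 100 °C
Reagents that add atoms: prop-2-en-1-ol, C=CCO
Why: Twofold nucleophilic aromatic substitution: allyloxide should displace first the 4‑chloride and then, on heating, the 2‑chloride, both activated by the ring nitrogen, while the 5‑bromide is not activated.

Step 10
Reactants: 13 2,4-bis(allyloxy)-5-bromopyridine; 14 (S)-4-[(tert-butyldimethylsilyl)oxy]cyclohex-2-en-1-one
Product: 17 2,4-bis(allyloxy)-5-{(1R,4S)-4-[(tert-butyldimethylsilyl)oxy]-1-[(trimethylsilyl)oxy]cyclohex-2-en-1-yl}pyridine, via [4,6-bis(allyloxy)pyridin-3-yl]lithium 15 (not isolated), via lithium tertiary alkoxide 16 (not isolated)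
Conditions: n-BuLi, THF, −78 °C; then 14, −78 °C; then Me3SiCl, −78 → 0 °C
Reagents that add atoms: chlorotrimethylsilane, C[Si](C)(C)Cl
Why: Bromine–lithium exchange gives aryllithium 15, whose 1,2‑addition to enone 14 from the face opposite the pseudoaxial C4′ silyloxy group should set C1′ with its oxygen cis to that group, and the alkoxide 16 is silylated in situ.

Step 11
Reactants: 17 2,4-bis(allyloxy)-5-{(1R,4S)-4-[(tert-butyldimethylsilyl)oxy]-1-[(trimethylsilyl)oxy]cyclohex-2-en-1-yl}pyridine; 11 (1R,2S,4aR,8aR)-2-methyl-1,2,4a,5,6,7,8,8a-octahydronaphthalene-1-carbaldehyde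
Product: 19 [2,4-bis(allyloxy)-5-{(1R,4S)-4-[(tert-butyldimethylsilyl)oxy]-1-[(trimethylsilyl)oxy]cyclohex-2-en-1-yl}pyridin-3-yl](Oct)methanol as both carbinol epimers, via 3-lithiopyridine 18 (not isolated)
Conditions: lithium 2,2,6,6-tetramethylpiperidide, THF, −78 → −40 °C; then 11, −78 °C; H2O
Reagents that add atoms: none
Why: Directed ortho‑metalation: the ring C–H flanked by the two allyloxy groups is the most acidic position and should be removed by the non‑nucleophilic amide base, and 18 adds to aldehyde 11 to give both carbinol epimers, which converge in step 13.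

Step 12
Reactants: 19 [2,4-bis(allyloxy)-5-{(1R,4S)-4-[(tert-butyldimethylsilyl)oxy]-1-[(trimethylsilyl)oxy]cyclohex-2-en-1-yl}pyridin-3-yl](Oct)methanol
Product: 20 (1R,4S)-1-{4,6-bis(allyloxy)-5-[hydroxy(Oct)methyl]pyridin-3-yl}cyclohex-2-ene-1,4-diol
Conditions: Bu4NF, THF, 0 °C → rt
Reagents that add atoms: none
Why: Fluoride‑mediated silyl ether cleavage should remove both silyl groups under the non‑acidic conditions that the ionisable tertiary allylic carbinol requires.

Step 13
Reactants: 20 (1R,4S)-1-{4,6-bis(allyloxy)-5-[hydroxy(Oct)methyl]pyridin-3-yl}cyclohex-2-ene-1,4-diol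
Product: 21 (4R)-4-{4,6-bis(allyloxy)-5-[(Oct)carbonyl]pyridin-3-yl}-4-hydroxycyclohex-2-en-1-one
Conditions: Dess–Martin periodinane, pyridine, CH2Cl2, 0 °C → rt
Reagents that add atoms: none
Why: Dess–Martin oxidation should convert both secondary alcohols into ketones and spare the tertiary alcohol, which removes the carbinol and C4′ stereocentres and leaves C1′ as the only stereocentre of the enone ring.

Step 14
Reactants: 21 (4R)-4-{4,6-bis(allyloxy)-5-[(Oct)carbonyl]pyridin-3-yl}-4-hydroxycyclohex-2-en-1-one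
Product: 22 (4R)-4-{4,6-bis(allyloxy)-5-[(Oct)carbonyl]pyridin-3-yl}-4-[(trimethylsilyl)oxy]cyclohex-2-en-1-one
Conditions: 1-(trimethylsilyl)imidazole, CH2Cl2, rt
Reagents that add atoms: 1-(trimethylsilyl)imidazole, C[Si](C)(C)n1ccnc1
Why: O‑Silylation with the strongly silylating imidazolide should cap the hindered tertiary hydroxyl under neutral conditions, so that it shields its face instead of directing the peroxide in the next step.

Step 15
Reactants: 22 (4R)-4-{4,6-bis(allyloxy)-5-[(Oct)carbonyl]pyridin-3-yl}-4-[(trimethylsilyl)oxy]cyclohex-2-en-1-one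
Product: 23 (1S,5S,6R)-5-{4,6-bis(allyloxy)-5-[(Oct)carbonyl]pyridin-3-yl}-5-[(trimethylsilyl)oxy]-7-oxabicyclo[4.1.0]heptan-2-one
Conditions: t-BuOOH, DBU, CH2Cl2, 0 °C
Reagents that add atoms: tert-butyl hydroperoxide, CC(C)(C)OO
Why: Weitz–Scheffer nucleophilic epoxidation: the peroxide anion should add to the enone β‑carbon C6′ anti to the pseudoaxial silyloxy group on C1′ (the pyridyl group being pseudoequatorial) and the enolate closes the oxirane, giving the epoxide trans to the silyloxy group and cis to the pyridine, while the isolated octalin and allyl ether alkenes are inert to the nucleophilic oxidant.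

Step 16
Reactants: 23 (1S,5S,6R)-5-{4,6-bis(allyloxy)-5-[(Oct)carbonyl]pyridin-3-yl}-5-[(trimethylsilyl)oxy]-7-oxabicyclo[4.1.0]heptan-2-one
Product: 24 (1R,2S,5R,6R)-2-{4,6-bis(allyloxy)-5-[(Oct)carbonyl]pyridin-3-yl}-7-oxabicyclo[4.1.0]heptane-2,5-diol
Conditions: NaBH4, CeCl3·7H2O, MeOH, −78 °C; then citric acid, MeOH, 0 °C
Reagents that add atoms: none
Why: Cerium‑assisted borohydride reduction (Luche conditions): hydride should attack the ketone anti to the neighbouring oxirane oxygen and give the C4′ alcohol cis to the epoxide, the hindered di‑ortho‑substituted aryl ketone is not reduced, and mild acidic methanolysis then removes the tertiary silyl ether.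

Step 17
Reactants: 24 (1R,2S,5R,6R)-2-{4,6-bis(allyloxy)-5-[(Oct)carbonyl]pyridin-3-yl}-7-oxabicyclo[4.1.0]heptane-2,5-diol
Product: 25 5-[(1R,2S,5R,6R)-2,5-dihydroxy-7-oxabicyclo[4.1.0]heptan-2-yl]-4-hydroxy-3-[(Oct)carbonyl]pyridin-2(1H)-one
Conditions: Pd(PPh3)4 (5 mol %), morpholine, THF, rt
Reagents that add atoms: none
Why: Tsuji–Trost deallylation: zerovalent palladium should ionise both allyl pyridyl ethers to π‑allyl complexes that morpholine traps, releasing the 4‑hydroxy‑2‑pyridone under neutral conditions that spare the epoxide and the octalin alkene.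

Step 18
Reactants: 25 5-[(1R,2S,5R,6R)-2,5-dihydroxy-7-oxabicyclo[4.1.0]heptan-2-yl]-4-hydroxy-3-[(Oct)carbonyl]pyridin-2(1H)-one
Product: 27 fischerin, via tetrakis(trimethylsilyl) ether 26 (not isolated)
Conditions: N,O-bis(trimethylsilyl)acetamide, CH2Cl2, rt; then MoO(O2)2(py)(HMPA), CH2Cl2, rt; then citric acid, MeOH
Reagents that add atoms: MoO(O2)2(py)(HMPA), O=[Mo]12(OO1)OO2.c1ccncc1.CN(C)P(=O)(N(C)C)N(C)C
Why: N‑Hydroxylation of a 2‑pyridone through its 2‑silyloxypyridine: per‑O‑silylation gives pyridine 26, whose ring nitrogen should accept oxygen from the electrophilic diperoxomolybdenum complex (not an epoxidant for isolated alkenes), and methanolysis of the silyl groups releases the N‑hydroxy‑2‑pyridone.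

Compound list
1 | hept-6-yn-1-ol | C#CCCCCCO | starting material
2 | (E)-7-iodohept-6-en-1-ol | OCCCCC/C=C/I | intermediate
3 | (E)-7-iodohept-6-enal | O=CCCCC/C=C/I | intermediate
4 | methyl (2Z,8E)-9-iodonona-2,8-dienoate | COC(=O)/C=C\CCCC/C=C/I | intermediate
5 | (E)-4,4,5,5-tetramethyl-2-(prop-1-en-1-yl)-1,3,2-dioxaborolane | C/C=C/B1OC(C)(C)C(C)(C)O1 | starting material
6 | methyl (2Z,8E,10E)-dodeca-2,8,10-trienoate (not isolated) | COC(=O)/C=C\CCCC/C=C/C=C/C | intermediate
7 | methyl rac-(1S,2S,4aR,8aR)-2-methyl-1,2,4a,5,6,7,8,8a-octahydronaphthalene-1-carboxylate (all-cis, cis-fused; racemate, one enantiomer drawn) | C[C@H]1C=C[C@H]2CCCC[C@H]2[C@H]1C(=O)OC | intermediate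
8 | methyl rac-(1R,2S,4aR,8aR)-2-methyl-1,2,4a,5,6,7,8,8a-octahydronaphthalene-1-carboxylate (racemate, one enantiomer drawn) | C[C@H]1C=C[C@H]2CCCC[C@H]2[C@@H]1C(=O)OC | intermediate
9 | rac-(1R,2S,4aR,8aR)-2-methyl-1,2,4a,5,6,7,8,8a-octahydronaphthalene-1-carbaldehyde (racemate, one enantiomer drawn) | C[C@H]1C=C[C@H]2CCCC[C@H]2[C@@H]1C=O | intermediate
10 | (4R,5R)-1,3-dimethyl-2-(Oct)-4,5-diphenylimidazolidine | C[C@H]1C=C[C@H]2CCCC[C@H]2[C@@H]1C3N(C)[C@H](c4ccccc4)[C@@H](c4ccccc4)N3C | intermediate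
11 | (1R,2S,4aR,8aR)-2-methyl-1,2,4a,5,6,7,8,8a-octahydronaphthalene-1-carbaldehyde (single enantiomer) | C[C@H]1C=C[C@H]2CCCC[C@H]2[C@@H]1C=O | intermediate
12 | 5-bromo-2,4-dichloropyridine | Clc1cc(Cl)c(Br)cn1 | starting material
13 | 2,4-bis(allyloxy)-5-bromopyridine | C=CCOc1ncc(Br)c(OCC=C)c1 | intermediate
14 | (S)-4-[(tert-butyldimethylsilyl)oxy]cyclohex-2-en-1-one | O=C1C=C[C@@H](O[Si](C)(C)C(C)(C)C)CC1 | starting material
15 | [4,6-bis(allyloxy)pyridin-3-yl]lithium (not isolated) | C=CCOc1ncc([Li])c(OCC=C)c1 | intermediate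
16 | lithium (1R,4S)-1-[4,6-bis(allyloxy)pyridin-3-yl]-4-[(tert-butyldimethylsilyl)oxy]cyclohex-2-en-1-olate (not isolated) | C=CCOc1ncc([C@]2(O[Li])C=C[C@@H](O[Si](C)(C)C(C)(C)C)CC2)c(OCC=C)c1 | intermediate
17 | 2,4-bis(allyloxy)-5-{(1R,4S)-4-[(tert-butyldimethylsilyl)oxy]-1-[(trimethylsilyl)oxy]cyclohex-2-en-1-yl}pyridine | C=CCOc1ncc([C@]2(O[Si](C)(C)C)C=C[C@@H](O[Si](C)(C)C(C)(C)C)CC2)c(OCC=C)c1 | intermediate
18 | 3-lithio derivative of 17 (not isolated) | C=CCOc1ncc([C@]2(O[Si](C)(C)C)C=C[C@@H](O[Si](C)(C)C(C)(C)C)CC2)c(OCC=C)c1[Li] | intermediate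
19 | [2,4-bis(allyloxy)-5-{(1R,4S)-4-[(tert-butyldimethylsilyl)oxy]-1-[(trimethylsilyl)oxy]cyclohex-2-en-1-yl}pyridin-3-yl](Oct)methanol, both carbinol epimers | C=CCOc1ncc([C@]2(O[Si](C)(C)C)C=C[C@@H](O[Si](C)(C)C(C)(C)C)CC2)c(OCC=C)c1C(O)[C@@H]1[C@@H](C)C=C[C@H]2CCCC[C@@H]12 | intermediate
20 | (1R,4S)-1-{4,6-bis(allyloxy)-5-[hydroxy(Oct)methyl]pyridin-3-yl}cyclohex-2-ene-1,4-diol, both carbinol epimers | C=CCOc1ncc([C@]2(O)C=C[C@@H](O)CC2)c(OCC=C)c1C(O)[C@@H]1[C@@H](C)C=C[C@H]2CCCC[C@@H]12 | intermediate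
21 | (4R)-4-{4,6-bis(allyloxy)-5-[(Oct)carbonyl]pyridin-3-yl}-4-hydroxycyclohex-2-en-1-one | C=CCOc1ncc([C@]2(O)C=CC(=O)CC2)c(OCC=C)c1C(=O)[C@@H]1[C@@H](C)C=C[C@H]2CCCC[C@@H]12 | intermediate
22 | (4R)-4-{4,6-bis(allyloxy)-5-[(Oct)carbonyl]pyridin-3-yl}-4-[(trimethylsilyl)oxy]cyclohex-2-en-1-one | C=CCOc1ncc([C@]2(O[Si](C)(C)C)C=CC(=O)CC2)c(OCC=C)c1C(=O)[C@@H]1[C@@H](C)C=C[C@H]2CCCC[C@@H]12 | intermediate
23 | (1S,5S,6R)-5-{4,6-bis(allyloxy)-5-[(Oct)carbonyl]pyridin-3-yl}-5-[(trimethylsilyl)oxy]-7-oxabicyclo[4.1.0]heptan-2-one | C=CCOc1ncc([C@@]2(O[Si](C)(C)C)CCC(=O)[C@H]3O[C@H]32)c(OCC=C)c1C(=O)[C@@H]1[C@@H](C)C=C[C@H]2CCCC[C@@H]12 | intermediate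
24 | (1R,2S,5R,6R)-2-{4,6-bis(allyloxy)-5-[(Oct)carbonyl]pyridin-3-yl}-7-oxabicyclo[4.1.0]heptane-2,5-diol | C=CCOc1ncc([C@@]2(O)CC[C@@H](O)[C@H]3O[C@H]32)c(OCC=C)c1C(=O)[C@@H]1[C@@H](C)C=C[C@H]2CCCC[C@@H]12 | intermediate
25 | 5-[(1R,2S,5R,6R)-2,5-dihydroxy-7-oxabicyclo[4.1.0]heptan-2-yl]-4-hydroxy-3-[(Oct)carbonyl]pyridin-2(1H)-one | C[C@H]1C=C[C@H]2CCCC[C@H]2[C@@H]1C(=O)c1c(O)c([C@@]2(O)CC[C@@H](O)[C@H]3O[C@H]32)c[nH]c1=O | intermediate
26 | tetrakis(trimethylsilyl) ether of 25 (2,4-bis(trimethylsilyloxy)pyridine, both cyclohexane hydroxyls silylated; not isolated) | C[Si](C)(C)Oc1ncc([C@@]2(O[Si](C)(C)C)CC[C@@H](O[Si](C)(C)C)[C@H]3O[C@H]32)c(O[Si](C)(C)C)c1C(=O)[C@@H]1[C@@H](C)C=C[C@H]2CCCC[C@@H]12 | intermediate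
27 | fischerin, 5-[(1R,2S,5R,6R)-2,5-dihydroxy-7-oxabicyclo[4.1.0]heptan-2-yl]-1,4-dihydroxy-3-[(Oct)carbonyl]pyridin-2(1H)-one | C[C@H]1C=C[C@H]2CCCC[C@H]2[C@@H]1C(=O)c1c(O)c([C@@]2(O)CC[C@@H](O)[C@H]3O[C@H]32)cn(O)c1=O | target

Total step count: 18. Longest linear sequence: 16 steps (steps 1–8, then 11–18); the pyridine branch (steps 9 and 10) joins at step 11.

Steps most likely to fail

Step 4. The thermal cycloaddition of the (Z)-enoate may show too little endo preference, or be outrun by Z→E isomerisation of the dienophile or by loss of the diene at the temperature needed, which would erode the cis‑fused all‑cis isomer. The fallback activates the dienophile as an aldehyde and separates coupling from cycloaddition; it sets out from 4 and returns at 9. Reduction of 4 with i-Bu2AlH gives (2Z,8E)-9-iodonona-2,8-dien-1-ol F1. Suzuki–Miyaura coupling of F1 with 5 (Pd(dppf)Cl2, CsF) gives (2Z,8E,10E)-dodeca-2,8,10-trien-1-ol F2. Oxidation with MnO2 gives (2Z,8E,10E)-dodeca-2,8,10-trienal F3, whose intramolecular Diels–Alder reaction should proceed at or below room temperature (if needed with Me2AlCl) with the stronger endo preference of an enal. This gives rac-(1S,2S,4aR,8aR)-2-methyl-1,2,4a,5,6,7,8,8a-octahydronaphthalene-1-carbaldehyde F4, which DBU epimerises at C1 to 9.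

Step 18. Oxygen transfer to nitrogen may be slow or unselective on the fully functionalised, persilylated substrate, and the epoxy diol may be opened under the Lewis‑acidic peroxomolybdenum conditions. The fallback forms the N–O bond before the epoxide exists and carries it as an allyl ether; it sets out from 21 and returns at 27. Deallylation of 21 (Pd(PPh3)4, morpholine) gives 4-hydroxy-5-[(1R)-1-hydroxy-4-oxocyclohex-2-en-1-yl]-3-[(Oct)carbonyl]pyridin-2(1H)-one F5. Silylation with N,O-bis(trimethylsilyl)acetamide gives the tris(trimethylsilyl) derivative of the pyridone diketone F6, which is oxidised in situ with MoO(O2)2(py)(HMPA) and methanolysed to 1,4-dihydroxy-5-[(1R)-1-hydroxy-4-oxocyclohex-2-en-1-yl]-3-[(Oct)carbonyl]pyridin-2(1H)-one F7. Allyl bromide and Cs2CO3 give 1,4-bis(allyloxy)-5-[(1R)-1-hydroxy-4-oxocyclohex-2-en-1-yl]-3-[(Oct)carbonyl]pyridin-2(1H)-one F8. The conditions of steps 14 to 16 then give in turn the C1′ trimethylsilyl ether of the bis(allyloxy)pyridinone F9, 1,4-bis(allyloxy)-5-{(1R,2S,6S)-5-oxo-2-[(trimethylsilyl)oxy]-7-oxabicyclo[4.1.0]heptan-2-yl}-3-[(Oct)carbonyl]pyridin-2(1H)-one F10 and 1,4-bis(allyloxy)-5-[(1R,2S,5R,6R)-2,5-dihydroxy-7-oxabicyclo[4.1.0]heptan-2-yl]-3-[(Oct)carbonyl]pyridin-2(1H)-one F11. Deallylation of F11 (Pd(PPh3)4, morpholine) gives 27.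

Step 15. The peroxide may attack the enone face syn to the silyloxy group, or the silyl ether may be lost under the basic conditions so that the free hydroxyl directs the oxidant; either would place the epoxide cis to the tertiary oxygen. The fallback replaces nucleophilic epoxidation by a hydroxyl‑directed one; it sets out from 22 and returns at 24. Corey–Bakshi–Shibata reduction of the enone carbonyl ((S)-2-methyl-CBS-oxazaborolidine, BH3·SMe2), under catalyst control, gives {2,4-bis(allyloxy)-5-[(1R,4R)-4-hydroxy-1-[(trimethylsilyl)oxy]cyclohex-2-en-1-yl]pyridin-3-yl}(Oct)methanone F12. Epoxidation with VO(acac)2 and t-BuOOH delivers oxygen syn to the new allylic hydroxyl, that is anti to the silyloxy group, and is selective for the allylic alcohol over the isolated alkenes. It gives {2,4-bis(allyloxy)-5-[(1R,2S,5R,6R)-5-hydroxy-2-[(trimethylsilyl)oxy]-7-oxabicyclo[4.1.0]heptan-2-yl]pyridin-3-yl}(Oct)methanone F13. Methanolysis of the silyl ether (citric acid, MeOH) gives 24.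

Further compounds
F1 | step 4 | (2Z,8E)-9-iodonona-2,8-dien-1-ol | OC/C=C\CCCC/C=C/I
F2 | step 4 | (2Z,8E,10E)-dodeca-2,8,10-trien-1-ol | OC/C=C\CCCC/C=C/C=C/C
F3 | step 4 | (2Z,8E,10E)-dodeca-2,8,10-trienal | O=C/C=C\CCCC/C=C/C=C/C
F4 | step 4 | rac-(1S,2S,4aR,8aR)-2-methyl-1,2,4a,5,6,7,8,8a-octahydronaphthalene-1-carbaldehyde | C[C@H]1C=C[C@H]2CCCC[C@H]2[C@H]1C=O
F5 | step 18 | 4-hydroxy-5-[(1R)-1-hydroxy-4-oxocyclohex-2-en-1-yl]-3-[(Oct)carbonyl]pyridin-2(1H)-one | O=c1[nH]cc([C@]2(O)C=CC(=O)CC2)c(O)c1C(=O)[C@@H]1[C@@H](C)C=C[C@H]2CCCC[C@@H]12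
F6 | step 18 | tris(trimethylsilyl) derivative of the pyridone diketone | C[Si](C)(C)Oc1ncc([C@]2(O[Si](C)(C)C)C=CC(=O)CC2)c(O[Si](C)(C)C)c1C(=O)[C@@H]1[C@@H](C)C=C[C@H]2CCCC[C@@H]12
F7 | step 18 | 1,4-dihydroxy-5-[(1R)-1-hydroxy-4-oxocyclohex-2-en-1-yl]-3-[(Oct)carbonyl]pyridin-2(1H)-one | O=c1n(O)cc([C@]2(O)C=CC(=O)CC2)c(O)c1C(=O)[C@@H]1[C@@H](C)C=C[C@H]2CCCC[C@@H]12
F8 | step 18 | 1,4-bis(allyloxy)-5-[(1R)-1-hydroxy-4-oxocyclohex-2-en-1-yl]-3-[(Oct)carbonyl]pyridin-2(1H)-one | O=c1n(OCC=C)cc([C@]2(O)C=CC(=O)CC2)c(OCC=C)c1C(=O)[C@@H]1[C@@H](C)C=C[C@H]2CCCC[C@@H]12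
F9 | step 18 | C1′ trimethylsilyl ether of the bis(allyloxy)pyridinone | O=c1n(OCC=C)cc([C@]2(O[Si](C)(C)C)C=CC(=O)CC2)c(OCC=C)c1C(=O)[C@@H]1[C@@H](C)C=C[C@H]2CCCC[C@@H]12
F10 | step 18 | 1,4-bis(allyloxy)-5-{(1R,2S,6S)-5-oxo-2-[(trimethylsilyl)oxy]-7-oxabicyclo[4.1.0]heptan-2-yl}-3-[(Oct)carbonyl]pyridin-2(1H)-one | O=c1n(OCC=C)cc([C@@]2(O[Si](C)(C)C)CCC(=O)[C@H]3O[C@H]32)c(OCC=C)c1C(=O)[C@@H]1[C@@H](C)C=C[C@H]2CCCC[C@@H]12
F11 | step 18 | 1,4-bis(allyloxy)-5-[(1R,2S,5R,6R)-2,5-dihydroxy-7-oxabicyclo[4.1.0]heptan-2-yl]-3-[(Oct)carbonyl]pyridin-2(1H)-one | O=c1n(OCC=C)cc([C@@]2(O)CC[C@@H](O)[C@H]3O[C@H]32)c(OCC=C)c1C(=O)[C@@H]1[C@@H](C)C=C[C@H]2CCCC[C@@H]12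
F12 | step 15 | {2,4-bis(allyloxy)-5-[(1R,4R)-4-hydroxy-1-[(trimethylsilyl)oxy]cyclohex-2-en-1-yl]pyridin-3-yl}(Oct)methanone | C=CCOc1ncc([C@]2(O[Si](C)(C)C)C=C[C@H](O)CC2)c(OCC=C)c1C(=O)[C@@H]1[C@@H](C)C=C[C@H]2CCCC[C@@H]12
F13 | step 15 | {2,4-bis(allyloxy)-5-[(1R,2S,5R,6R)-5-hydroxy-2-[(trimethylsilyl)oxy]-7-oxabicyclo[4.1.0]heptan-2-yl]pyridin-3-yl}(Oct)methanone | C=CCOc1ncc([C@@]2(O[Si](C)(C)C)CC[C@@H](O)[C@H]3O[C@H]32)c(OCC=C)c1C(=O)[C@@H]1[C@@H](C)C=C[C@H]2CCCC[C@@H]12
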